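I wanted to know which form of G stood highest after 50 h in south-west and in north, and how high.

1. which of these there is most of at the end, counted by the G in it, south-west (L / G.Z / G / E)
2. which of these there is most of at the end, counted by the G in it, north (L / G.Z / G / E)
3. final amount of the leader among these, as a percentage of the G charged, in south-west
4. final amount of the leader among these, as a percentage of the G charged, in north

- south-west: G 0.050 M; Q 8.1 mM (held); X 0.0500 M; temperature −10 °C; time 50 h
- north: G 0.050 M; Q 8.1 mM (held); X 0.0500 M; temperature −20 °C; time 50 h

    G → L (k1 = 0.013 /h, Ea1 = 89.0 kJ/mol)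
    Q ⇌ Z, rate k2*(csat - [Z]) (k2 = 0.18 /h, csat = 8.1 mM)
    G.Z → E (k3 = 0.12 /h, Ea3 = 76.0 kJ/mol)
    G + Z → G.Z (k4 = 2.2 /M/h, Ea4 = 52.0 kJ/mol)
    Z + X → Z.X (k5 = 1.2 /M/h, Ea5 = 44.0 kJ/mol)
    (constants at −20 °C)

- at the start none of Z is dissolved
- the constants hold at −20 °C; other temperatures follow from the activation energies

I balanced Z, whose saturation level 8.1 mM lies below the charge of G. I wrote k_t for the transfer, k_L for G → L, k_c for G + Z and k_x for Z + X. In north, Z approached its balance with a time constant of about 2.86 h, far shorter than the run, so I set gain equal to loss:

k_t (c_sat − cZ) = (k_c cG + k_x cX) cZ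

G goes to L at k_L and to G.Z at k_c cZ. Dividing the two at the starting charges gave:

B = k_L (k_t + k_c cG + k_x cX) / (k_c k_t c_sat)

In north B was 1.42. For south-west, k_L rose 4.99-fold, k_c 2.56-fold and k_x 2.21-fold, giving 4.70. B, the branch number, is the G sent to L for each G captured by Z, a selectivity factor. It exceeded one in both flasks, so L should outrun G.Z and E together.

One number was not enough, because B is silent on the G left. I added:

G left = exp(−k_L (1 + 1/B) t), L = (1 − G left) B / (1 + B)

North gave G 33.0% and L 39.3%, a narrow lead. South-west gave G 1.96% and L 80.8%.

The forecast named L in south-west at 78% (74% to 82%) and L in north at 39% (36% to 42%), holding that “capture of G is limited, so the first-order loss to L leads”. My south-west figure stood above its value.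

The simulation gave L at 78.9% in south-west and L at 39.6% in north, inside both ranges. In south-west, Z was made 1.12 times as fast as it was used at 8.11 h and 1.07 times at 50.0 h, and cZ stood at 5.46 mM at the end, above the 2.45 mM I had reckoned at the starting charges. With that final level, B in south-west read 2.11, and the flask's L over G.Z plus E, 3.98, lay between the final and starting values.

For the flask like south-west kept at −35 °C, B came to 0.294, below one, with G 81.9% and L 4.11%. That flask's run held G at 82.9% and L at 4.16%.

The rate constants belong to no real substance, and the outcome is calculated.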